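**Strategy.** The cyclohexene ring A (C1–C5, C10), fused to the butenolide, is cut at two bonds: lactone α-carbon C4 to quaternary C5, and allylic C2 to the furan-bearing methine C1. This leaves a vinylacetic acid unit and a cyclohexene (ring B) carrying a 2-furyl carbinol. The key step exploits the allylic 1,3-relationship C1–C10–C5: an Ireland–Claisen shift from the C1 oxygen forms C4–C5 with chirality transfer, then acid turns the resulting alkenylfuran into the C1 furfuryl cation, which the vinyl terminus C2 captures while the lactone closes. Ring A and the butenolide thus form in one flask from a monocyclic but-3-enoate ester.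

Key step: step 10

Remark on numbering: clerodane-type locants are used for all compounds: C1 = CH carrying the furan, C2 = ring CH2, C3 = olefinic CH, C4 = lactone α-carbon, C5 = quaternary carbon carrying C19H2–O, C6 = CH2, C7 = CH–OAc, C8 = C(=C17H2), C9 = quaternary carbon carrying the C20 methyl and C11H2, C10 = ring-fusion CH, C12 = ketone, C13–C16 = furan carbons (C13 on C12, C16 on C1), C18 = lactone carbonyl; ring A = C1–C5/C10, ring B = C5–C10, ring C = the seven-membered ring; the β-face is the face of C11 and of the acetate.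

Step 1
Reactants: 1 2-methylcyclohexane-1,3-dione; 2 tert-butyl bromoacetate
Product: 3 triketo ester
Conditions: NaH, DMF, 0 → 50 °C
Reagents that add atoms: none
Why: C-alkylation (SN2) of the stabilized 1,3-dione enolate by the reactive α-bromo ester puts the C11–C12 arm on the future C9, giving a still achiral product.

Step 2
Reactants: 3 triketo ester
Product: 4 (1R,2R)-ketol
Conditions: (S)-1-methyl-3,3-diphenyltetrahydro-1H,3H-pyrrolo[1,2-c][1,3,2]oxazaborole [(S)-Me-CBS] (10 mol%), BH3·SMe2 (0.6 equiv), THF, −40 °C; MeOH, aqueous work-up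
Reagents that add atoms: none
Why: CBS reduction used as a desymmetrization: the catalyst should fix the carbinol as R (quaternary carbon as large group) while hydride enters anti to the bulky CH2CO2tBu arm, so only the pro-C10 carbonyl is reduced and C9 becomes R, with substoichiometric borane limiting diol formation.

Step 3
Reactants: 4 ketol
Product: 5 hydroxy ketal
Conditions: Me3SiOCH2CH2OSiMe3, Me3SiOTf (5 mol%), CH2Cl2, −78 → −20 °C; pyridine quench
Reagents that add atoms: 1,2-bis(trimethylsilyloxy)ethane, C[Si](C)(C)OCCO[Si](C)(C)C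
Why: low-temperature silyl-transfer ketalization should mask the C8 ketone without lactonizing the cis-hydroxy tert-butyl ester or cleaving the ester.

Step 4
Reactants: 5 hydroxy ketal
Product: 6 keto ketal
Conditions: Dess–Martin periodinane, NaHCO3, CH2Cl2, 0 → 23 °C
Reagents that add atoms: none
Why: Dess–Martin oxidation returns the carbinol to the ketone, so the two former carbonyls are now differentiated (C10 ketone, C8 ketal) with the R centre C9 untouched.

Step 5
Reactants: 6 keto ketal
Product: 7 α-alkoxymethyl ketone
Conditions: LiN(iPr)2, THF, −78 °C; Me3SiCH2CH2OCH2Cl, −78 → 0 °C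
Reagents that add atoms: 2-(trimethylsilyl)ethoxymethyl chloride, C[Si](C)(C)CCOCCl
Why: enolate alkylation at C5, the only enolizable position of the ketone (C9 is quaternary), by a fast α-chloro ether electrophile installs C19 as a protected hydroxymethyl group; the new C5 centre is erased in step 6.

Step 6
Reactants: 7 α-alkoxymethyl ketone
Product: 8 enol triflate
Conditions: KN(SiMe3)2, THF, −78 °C; PhNTf2, −78 → 0 °C
Reagents that add atoms: N-phenylbis(trifluoromethanesulfonimide), O=S(=O)(N(c1ccccc1)S(=O)(=O)C(F)(F)F)C(F)(F)F
Why: enol triflate formation from the only possible enolate should give the tetrasubstituted C5=C10 triflate regiospecifically.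

Step 7
Reactants: 8 enol triflate; 9 2-(tributylstannyl)furan
Product: 10 furyl ketone
Conditions: CO (1 atm), Pd(PPh3)4 (5 mol%), LiCl, 1,4-dioxane, 80 °C
Reagents that add atoms: carbon monoxide, [C-]#[O+]
Why: carbonylative Stille coupling (oxidative addition of the triflate to zerovalent palladium, CO insertion, transmetalation from tin) introduces C1 as the furyl ketone, the hindered alkenyl–palladium favouring CO insertion over direct coupling.

Step 8
Reactants: 10 furyl ketone
Product: 11 (R)-carbinol
Conditions: 1-methyl-3,3-diphenyltetrahydro-1H,3H-pyrrolo[1,2-c][1,3,2]oxazaborole [Me-CBS] (20 mol%, its enantiomer chosen for the (R)-carbinol), BH3·SMe2, toluene, −40 °C; MeOH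
Reagents that add atoms: none
Why: CBS 1,2-reduction in which the twisted, fully substituted cyclohexenyl group should act as the large and the flat 2-furyl as the small substituent, so that the chosen catalyst enantiomer gives the (R)-carbinol at C1, the stereocentre that later controls C5.

Step 9
Reactants: 11 (R)-carbinol; 12 but-3-enoic acid
Product: 13 but-3-enoate
Conditions: dicyclohexylcarbodiimide, 4-(dimethylamino)pyridine (5 mol%), CH2Cl2, 0 °C
Reagents that add atoms: none
Why: Steglich esterification under neutral conditions should acylate the acid-labile furfuryl allylic alcohol without ionization, the low temperature limiting isomerization to the crotonate.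

Step 10
Reactants: 13 but-3-enoate
Product: 16 tricyclic butenolide keto acid, via silyl ketene acetal 14 (not isolated), via Claisen silyl ester 15 (not isolated)
Conditions: KN(SiMe3)2, Me3SiCl, toluene, −78 → 23 °C; then (CF3)2CHOH, CF3SO3H, 0 → 23 °C; then H2O
Reagents that add atoms: water, O; chlorotrimethylsilane, C[Si](C)(C)Cl (silicon only in 14 and 15)
Why: Enolization and O-silylation give silyl dienolate 14, whose chair [3,3] shift through the α-carbon (Ireland–Claisen rearrangement) breaks C1–O and forms C4–C5 in 15; triflic acid then strips the SEM ether, ketal and tert-butyl ester, protonates the 2-alkenylfuran at C10 to the C1 furfuryl cation, and the terminal vinyl carbon C2 attacks it with loss of the acidic C4 proton, a proton-initiated Prins-type cation–olefin cyclization, these two being the closest known reaction types. Ring A closes by 6-endo attack of the vinyl π-bond on the exocyclic cation through a chair, and the butenolide closes by 5-exo-trig lactonization of the C19 hydroxyl onto the C18 carboxyl. C5 is set by 1,3-chirality transfer from the (R)-carbinol: the oxygen lies on the β-face with H inside and furyl outside to avoid allylic 1,3-strain with C19, so C4 is delivered to the β-face. C10 and C1 are set in the cyclization: protonation is reversible and the chair with C4 and the cationic C1 both equatorial on ring B (trans fusion, furyl equatorial) should win, since the cis alternative forces C4 syn-axial to the C11 arm. The step needs C–C capture of the cation to beat oligomerization and tert-butylation of the furan: capture by the carboxyl oxygens is reversible, toluene scavenges the tert-butyl cation, and because C9 has no hydrogen the liberated C8 ketone cannot draw the alkene into conjugation.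

Step 11
Reactants: 16 tricyclic butenolide keto acid
Product: 17 tetracyclic diketone
Conditions: (CF3CO)2O, CH2Cl2 (0.005 M), 0 → 23 °C
Reagents that add atoms: none
Why: intramolecular Friedel–Crafts acylation of the activated acid, whose C11–C12 tether can reach only furan C13, should close the seven-membered ring C, the equatorial C11 and furyl groups being already gauche for the trans fusion.

Step 12
Reactants: 17 tetracyclic diketone
Product: 18 exocyclic alkene
Conditions: Zn, CH2Br2, TiCl4, THF–CH2Cl2, 0 → 23 °C
Reagents that add atoms: dibromomethane, BrCBr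
Why: Takai–Lombardo methylenation with the non-basic zinc/titanium methylene reagent should convert the saturated C8 ketone and leave the less electrophilic furan-conjugated C12 ketone (a vinylogous ester), the lactone and the base-sensitive C1 centre.

Step 13
Reactants: 18 exocyclic alkene
Product: 19 allylic alcohol
Conditions: SeO2 (0.5 equiv), tBuOOH, CH2Cl2, 0 → 23 °C
Reagents that add atoms: tert-butyl hydroperoxide, CC(C)(C)OO; selenium dioxide, O=[Se]=O (relays the oxygen)
Why: SeO2 allylic oxidation (ene reaction, then [2,3]-shift) can only functionalize C7 (C9 is quaternary), and oxygen should arrive on the β-face because the α-face of C7 is shielded by the syn-axial C19 and C20 groups, giving the equatorial 7β-alcohol.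

Step 14
Reactants: 19 allylic alcohol
Product: 20 target acetate
Conditions: Ac2O, 4-(dimethylamino)pyridine (cat.), pyridine, CH2Cl2, 0 → 23 °C
Reagents that add atoms: acetic anhydride, CC(=O)OC(C)=O
Why: acylation of the secondary allylic alcohol with retention at C7 completes the target.

**Compound list**

1 | 2-methylcyclohexane-1,3-dione | CC1C(=O)CCCC1=O | starting material
2 | tert-butyl bromoacetate | CC(C)(C)OC(=O)CBr | starting material
3 | tert-butyl 2-(1-methyl-2,6-dioxocyclohexyl)acetate | CC1(CC(=O)OC(C)(C)C)C(=O)CCCC1=O | intermediate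
4 | tert-butyl 2-[(1R,2R)-2-hydroxy-1-methyl-6-oxocyclohexyl]acetate | C[C@]1(CC(=O)OC(C)(C)C)C(=O)CCC[C@H]1O | intermediate
5 | tert-butyl 2-[(6R,7R)-7-hydroxy-6-methyl-1,4-dioxaspiro[4.5]decan-6-yl]acetate | C[C@]1(CC(=O)OC(C)(C)C)C2(OCCO2)CCC[C@H]1O | intermediate
6 | tert-butyl 2-[(6R)-6-methyl-7-oxo-1,4-dioxaspiro[4.5]decan-6-yl]acetate | C[C@]1(CC(=O)OC(C)(C)C)C2(OCCO2)CCCC1=O | intermediate
7 | tert-butyl 2-[(6R)-6-methyl-7-oxo-8-{[2-(trimethylsilyl)ethoxy]methyl}-1,4-dioxaspiro[4.5]decan-6-yl]acetate (both C-8 epimers) | C[C@]1(CC(=O)OC(C)(C)C)C2(OCCO2)CCC(COCC[Si](C)(C)C)C1=O | intermediate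
8 | tert-butyl 2-[(6R)-6-methyl-7-{[(trifluoromethyl)sulfonyl]oxy}-8-{[2-(trimethylsilyl)ethoxy]methyl}-1,4-dioxaspiro[4.5]dec-7-en-6-yl]acetate | C[C@]1(CC(=O)OC(C)(C)C)C2(OCCO2)CCC(COCC[Si](C)(C)C)=C1OS(=O)(=O)C(F)(F)F | intermediate
9 | 2-(tributylstannyl)furan | CCCC[Sn](CCCC)(CCCC)c1ccco1 | starting material
10 | tert-butyl 2-[(6R)-7-(furan-2-carbonyl)-6-methyl-8-{[2-(trimethylsilyl)ethoxy]methyl}-1,4-dioxaspiro[4.5]dec-7-en-6-yl]acetate | C[C@]1(CC(=O)OC(C)(C)C)C2(OCCO2)CCC(COCC[Si](C)(C)C)=C1C(=O)c1ccco1 | intermediate
11 | tert-butyl 2-[(6R)-7-[(R)-furan-2-yl(hydroxy)methyl]-6-methyl-8-{[2-(trimethylsilyl)ethoxy]methyl}-1,4-dioxaspiro[4.5]dec-7-en-6-yl]acetate | C[C@]1(CC(=O)OC(C)(C)C)C2(OCCO2)CCC(COCC[Si](C)(C)C)=C1[C@@H](O)c1ccco1 | intermediate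
12 | but-3-enoic acid | C=CCC(=O)O | starting material
13 | tert-butyl 2-[(6R)-7-[(R)-(but-3-enoyloxy)(furan-2-yl)methyl]-6-methyl-8-{[2-(trimethylsilyl)ethoxy]methyl}-1,4-dioxaspiro[4.5]dec-7-en-6-yl]acetate | C[C@]1(CC(=O)OC(C)(C)C)C2(OCCO2)CCC(COCC[Si](C)(C)C)=C1[C@@H](OC(=O)CC=C)c1ccco1 | intermediate
14 | O-trimethylsilyl ketene acetal of 13 (1-[(trimethylsilyl)oxy]buta-1,3-dien-1-yl ether of 11; ketene acetal geometry open) | C[C@]1(CC(=O)OC(C)(C)C)C2(OCCO2)CCC(COCC[Si](C)(C)C)=C1[C@@H](OC(O[Si](C)(C)C)=CC=C)c1ccco1 | intermediate
15 | trimethylsilyl 2-[(6R,7Z,8R)-6-(2-tert-butoxy-2-oxoethyl)-7-(furan-2-ylmethylidene)-6-methyl-8-{[2-(trimethylsilyl)ethoxy]methyl}-1,4-dioxaspiro[4.5]decan-8-yl]but-3-enoate (C-4 epimers; C5 as in the target) | C[C@]1(CC(=O)OC(C)(C)C)C2(OCCO2)CC[C@@](COCC[Si](C)(C)C)(C(C=C)C(=O)O[Si](C)(C)C)/C1=C/c1ccco1 | intermediate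
16 | tricyclic butenolide keto acid: trans-fused rings A and B with Δ3-18,19-olide, 1β-(furan-2-yl), 8-oxo, 9α-methyl, 9β-CH2CO2H (1R,5S,9R,10S) | O=C1CC[C@@]23COC(=O)C2=CC[C@@H](c2ccco2)[C@@H]3[C@@]1(C)CC(=O)O | intermediate
17 | tetracyclic diketone: 16 with C12 bonded to furan C13 (ring C closed), 8,12-dioxo (1R,5S,9R,10S) | O=C1CC[C@@]23COC(=O)C2=CC[C@H]2c4occc4C(=O)C[C@]1(C)[C@@H]23 | intermediate
18 | 8(17)-methylene-12-oxo tetracycle (1R,5S,9R,10R) | C=C1CC[C@@]23COC(=O)C2=CC[C@H]2c4occc4C(=O)C[C@]1(C)[C@@H]23 | intermediate
19 | 7β-hydroxy-8(17)-methylene-12-oxo tetracycle (1R,5S,7S,9R,10R) | C=C1[C@@H](O)C[C@@]23COC(=O)C2=CC[C@H]2c4occc4C(=O)C[C@]1(C)[C@@H]23 | intermediate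
20 | 7β-acetoxy-8(17)-methylene-12-oxo tetracycle (1R,5S,7S,9R,10R), CNP0273675.1 | C=C1[C@@H](OC(C)=O)C[C@@]23COC(=O)C2=CC[C@H]2c4occc4C(=O)C[C@]1(C)[C@@H]23 | target

Total step count: 14. Longest linear sequence: 14 steps (1 → 20).

**Steps most likely to fail**

1. Step 10. The terminal alkene is a weak π-nucleophile: under the acid the α-vinyl lactone may drift to the α-ethylidene lactone, or the alkenylfuran may oligomerize, before ring A closes. Fallback, setting out from 11 and returning at 16: a silicon-directed terminator (vinylsilane-terminated cation–olefin cyclization). Jones oxidation (CrO3, H2SO4, acetone) of commercial 4-(trimethylsilyl)but-3-yn-1-ol would give 4-(trimethylsilyl)but-3-ynoic acid F1. Cis-semihydrogenation (H2, Pd/CaCO3 poisoned with Pb(OAc)2, quinoline) would give (Z)-4-(trimethylsilyl)but-3-enoic acid F2, and carbodiimide coupling with 11 the vinylsilane ester F3. The same rearrangement and acid treatment would then end in ipso attack of the C1 cation on the silicon-bearing C2 with loss of the silyl group, giving the Δ2 lactone F4. 1,8-Diazabicyclo[5.4.0]undec-7-ene would then move the double bond into conjugation to give 16.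

2. Step 11. Acylation at the less nucleophilic β-position C13 to close a seven-membered ring is slow, so intermolecular acylation at the free α-position C15 or acid-induced degradation of the furan may take over. Fallback, setting out from 16 and returning at 17: electrophilic amide activation. Coupling with Me2NH·HCl (EDC·HCl, iPr2NEt) would give the dimethylamide F5. Tf2O with 2-fluoropyridine (CH2Cl2, −78 → 0 °C) would generate an O-triflyl iminium electrophile that closes onto C13 (intramolecular Vilsmeier–Haack-type acylation), and aqueous NaHCO3 would hydrolyse the iminium to 17.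

3. Step 13. Facial selectivity in the [2,3]-shift may be poor, with oxygen arriving on the α-face, and the alcohol may be overoxidized to the enone. Fallback, setting out from 18 and returning at 20: if the 7α-alcohol F6 is the main product, a Mitsunobu reaction with acetic acid (PPh3, diisopropyl azodicarboxylate, THF) would invert C7 and install the acetate in one operation, arriving directly at 20.

**Further compounds**

F1 | step 10 | 4-(trimethylsilyl)but-3-ynoic acid | C[Si](C)(C)C#CCC(=O)O
F2 | step 10 | (Z)-4-(trimethylsilyl)but-3-enoic acid | C[Si](C)(C)/C=C\CC(=O)O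
F3 | step 10 | (Z)-4-(trimethylsilyl)but-3-enoate ester of 11 | C[C@]1(CC(=O)OC(C)(C)C)C2(OCCO2)CCC(COCC[Si](C)(C)C)=C1[C@@H](OC(=O)C/C=C\[Si](C)(C)C)c1ccco1
F4 | step 10 | Δ2 isomer of 16 (C2=C3, C4–H; C-4 epimers) | O=C1CC[C@@]23COC(=O)C2C=C[C@@H](c2ccco2)[C@@H]3[C@@]1(C)CC(=O)O
F5 | step 11 | N,N-dimethylamide of 16 | O=C1CC[C@@]23COC(=O)C2=CC[C@@H](c2ccco2)[C@@H]3[C@@]1(C)CC(=O)N(C)C
F6 | step 13 | 7α-hydroxy epimer of 19 | C=C1[C@H](O)C[C@@]23COC(=O)C2=CC[C@H]2c4occc4C(=O)C[C@]1(C)[C@@H]23
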